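**Retrosynthetic overview**

1. Germacrane numbering is used: ring A = carbocycle C1–C10; ring B = lactone O–C8–C7–C11–C12; C13 = exocyclic CH2; C14 on C10; C15 on C4. Target 20 ⇒ epoxy alcohol 19 (C6 acetylation) ⇒ hydroxy triene lactone 18 (hydroxyl-directed epoxidation of C4=C5).
2. Key disconnection is C6–C7 of ring A. C7 is the β-carbon of ring B, so C13–C11–C7 is a 2-carbonyl-allyl unit, and C6 carries oxygen. Hence 18 ⇒ 16, a C6 aldehyde with a C13 bromide whose only ring is an endocyclic butenolide. A chromium-mediated SE2' allylation closes ring A, sets C6 and C7, and moves the double bond out to C11=C13.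
3. Ring B of 16 comes from ring-closing metathesis of 15, the 2-(bromomethyl)acrylate of the C8 carbinol.
4. The chain holds the unit O–C–CH2–C(CH3)=CH–C twice. Two catalytic asymmetric vinylogous Mukaiyama aldol additions of one silyl dienolate (3), first to crotonaldehyde and then to enal 8, set C8, C2 and both E-trisubstituted alkenes.
5. Order of ring formation: ring B (step 12), ring A (step 13), oxirane (step 14).

Key step: step 13

Assumption: the (S,S)-antipode of the chiral bisphosphoramide is taken to direct the dienolate to the Si face of a conjugated aldehyde, which gives the S carbinols drawn; if the sense of induction is the reverse, the (R,R)-antipode is used in steps 2 and 6.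

**Route**

Step 1
Reactants: 1 ethyl 3-methylbut-2-enoate
Product: 3 tert-butyl[(1-ethoxy-3-methylbuta-1,3-dien-1-yl)oxy]dimethylsilane, via lithium dienolate 2 (not isolated)
Conditions: LiN(i-Pr)2 (commercial solution), THF, −78 °C; then TBSCl, DMPU, −78 °C to rt; distillation (made once, in quantity for steps 2 and 6)
Reagents that add atoms: tert-butyldimethylsilyl chloride, CC(C)(C)[Si](C)(C)Cl
Why: Kinetic γ-deprotonation of the senecioate gives the extended lithium dienolate 2, which is O-silylated in the presence of DMPU (silyl ketene acetal formation); no stereocenter is formed and the ketene acetal geometry is of no consequence.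

Step 2
Reactants: 3 tert-butyl[(1-ethoxy-3-methylbuta-1,3-dien-1-yl)oxy]dimethylsilane; 4 (E)-but-2-enal
Product: 5 ethyl (2E,5S,6E)-5-hydroxy-3-methylocta-2,6-dienoate
Conditions: SiCl4 (1.1 equiv), (S,S)-bisphosphoramide (pentamethylene-linked dimer of the phosphoramide of N,N'-dimethyl-1,1'-binaphthyl-2,2'-diamine, 5 mol %), i-Pr2NEt (10 mol %), CH2Cl2, −78 °C; aqueous work-up
Reagents that add atoms: none
Why: Lewis-base-activated SiCl4 vinylogous Mukaiyama aldol addition, in which the phosphoramide-bound trichlorosilyl cation activates the enal for 1,2-attack by the γ-carbon of 3 through an open transition state, the s-trans dienolate giving the 2E-enoate and the catalyst directing attack to the Si face so that the carbinol (the future C8) is S.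

Step 3
Reactants: 5 ethyl (2E,5S,6E)-5-hydroxy-3-methylocta-2,6-dienoate
Product: 6 ethyl (2E,5S,6E)-5-{[tert-butyl(dimethyl)silyl]oxy}-3-methylocta-2,6-dienoate
Conditions: TBSCl, imidazole, DMF, rt
Reagents that add atoms: tert-butyldimethylsilyl chloride, CC(C)(C)[Si](C)(C)Cl
Why: Standard silylation of a secondary allylic alcohol, which masks the future lactone oxygen through the hydride reductions and the second aldol addition.

Step 4
Reactants: 6 ethyl (2E,5S,6E)-5-{[tert-butyl(dimethyl)silyl]oxy}-3-methylocta-2,6-dienoate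
Product: 7 (2E,5S,6E)-5-{[tert-butyl(dimethyl)silyl]oxy}-3-methylocta-2,6-dien-1-ol
Conditions: i-Bu2AlH (2.2 equiv), CH2Cl2, −78 °C; Rochelle salt work-up
Reagents that add atoms: none
Why: 1,2-Reduction of the conjugated ester by i-Bu2AlH gives the allylic alcohol without touching the alkenes or the silyl ether.

Step 5
Reactants: 7 (2E,5S,6E)-5-{[tert-butyl(dimethyl)silyl]oxy}-3-methylocta-2,6-dien-1-ol
Product: 8 (2E,5S,6E)-5-{[tert-butyl(dimethyl)silyl]oxy}-3-methylocta-2,6-dienal
Conditions: MnO2 (activated, excess), CH2Cl2, rt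
Reagents that add atoms: none
Why: MnO2 oxidises the primary allylic alcohol to the E-enal selectively and without over-oxidation.

Step 6
Reactants: 8 (2E,5S,6E)-5-{[tert-butyl(dimethyl)silyl]oxy}-3-methylocta-2,6-dienal; 3 tert-butyl[(1-ethoxy-3-methylbuta-1,3-dien-1-yl)oxy]dimethylsilane
Product: 9 ethyl (2E,5S,6E,9S,10E)-9-{[tert-butyl(dimethyl)silyl]oxy}-5-hydroxy-3,7-dimethyldodeca-2,6,10-trienoate
Conditions: SiCl4 (1.1 equiv), (S,S)-bisphosphoramide (5 mol %), i-Pr2NEt (10 mol %), CH2Cl2, −78 °C; aqueous work-up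
Reagents that add atoms: none
Why: Second vinylogous Mukaiyama aldol addition under the same catalyst control (Si-face attack on the β,β-disubstituted enal, the remote silyloxy stereocenter being without influence) sets the S carbinol that becomes C2 and the E-configured enoate that becomes C4=C5.

Step 7
Reactants: 9 ethyl (2E,5S,6E,9S,10E)-9-{[tert-butyl(dimethyl)silyl]oxy}-5-hydroxy-3,7-dimethyldodeca-2,6,10-trienoate
Product: 10 (2E,5S,6E,9S,10E)-9-{[tert-butyl(dimethyl)silyl]oxy}-3,7-dimethyldodeca-2,6,10-triene-1,5-diol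
Conditions: i-Bu2AlH (3.3 equiv), CH2Cl2, −78 °C; Rochelle salt work-up
Reagents that add atoms: none
Why: 1,2-Reduction of the enoate by i-Bu2AlH in the presence of the free secondary alcohol (one extra equivalent consumed as the alkoxide) gives the diol.

Step 8
Reactants: 10 (2E,5S,6E,9S,10E)-9-{[tert-butyl(dimethyl)silyl]oxy}-3,7-dimethyldodeca-2,6,10-triene-1,5-diol
Product: 11 (2E,5S,6E,9S,10E)-9-{[tert-butyl(dimethyl)silyl]oxy}-5-hydroxy-3,7-dimethyldodeca-2,6,10-trienal
Conditions: TEMPO (10 mol %), PhI(OAc)2 (1.1 equiv), CH2Cl2, rt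
Reagents that add atoms: none
Why: The oxoammonium oxidation is selective for the primary allylic alcohol over the secondary one and stops at the aldehyde, giving the E-enal that carries the future C6.

Step 9
Reactants: 11 (2E,5S,6E,9S,10E)-9-{[tert-butyl(dimethyl)silyl]oxy}-5-hydroxy-3,7-dimethyldodeca-2,6,10-trienal
Product: 12 (2E,5S,6E,9S,10E)-9-{[tert-butyl(dimethyl)silyl]oxy}-3,7-dimethyl-1-oxododeca-2,6,10-trien-5-yl acetate
Conditions: Ac2O, pyridine, DMAP (cat.), CH2Cl2, 0 °C
Reagents that add atoms: acetic anhydride, CC(=O)OC(C)=O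
Why: Acetylation of the secondary allylic alcohol installs the C2 acetate of the target under weakly basic conditions that should not trigger vinylogous elimination of the δ-acyloxy enal.

Step 10
Reactants: 12 (2E,5S,6E,9S,10E)-9-{[tert-butyl(dimethyl)silyl]oxy}-3,7-dimethyl-1-oxododeca-2,6,10-trien-5-yl acetate
Product: 13 (2E,5S,6E,9S,10E)-9-hydroxy-3,7-dimethyl-1-oxododeca-2,6,10-trien-5-yl acetate
Conditions: HF·pyridine, pyridine, THF, 0 °C to rt
Reagents that add atoms: none
Why: Buffered, non-basic fluoride cleavage of the Si–O bond frees the C8 hydroxyl while the enal and the δ-acetoxy group (which a basic fluoride source could eliminate) survive.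

Step 11
Reactants: 13 (2E,5S,6E,9S,10E)-9-hydroxy-3,7-dimethyl-1-oxododeca-2,6,10-trien-5-yl acetate; 14 2-(bromomethyl)prop-2-enoic acid
Product: 15 (2E,4S,6E,8S,10E)-8-(acetyloxy)-6,10-dimethyl-12-oxododeca-2,6,10-trien-4-yl 2-(bromomethyl)prop-2-enoate
Conditions: 14 (1.5 equiv), DCC, DMAP (5 mol %), CH2Cl2, 0 °C
Reagents that add atoms: none
Why: Steglich esterification at 0 °C with only catalytic DMAP, so that O-acylation outruns displacement of the allylic bromide; the C8 configuration is retained because the C–O bond is not touched.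

Step 12
Reactants: 15 (2E,4S,6E,8S,10E)-8-(acetyloxy)-6,10-dimethyl-12-oxododeca-2,6,10-trien-4-yl 2-(bromomethyl)prop-2-enoate
Product: 16 (2E,5S,6E)-8-[(2S)-4-(bromomethyl)-5-oxo-2,5-dihydrofuran-2-yl]-3,7-dimethyl-1-oxoocta-2,6-dien-5-yl acetate
Conditions: second-generation Grubbs catalyst (H2IMes)(PCy3)Cl2Ru=CHPh (5 mol %), CH2Cl2 (5 mM), 40 °C
Reagents that add atoms: none
Why: Ring-closing metathesis between the propenyl group and the 1,1-disubstituted acrylate closes the five-membered butenolide (ring B at the butenolide oxidation pattern) with loss of propene, the trisubstituted and enal alkenes being inert, and places the bromomethyl group on C11.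

Step 13
Reactants: 16 (2E,5S,6E)-8-[(2S)-4-(bromomethyl)-5-oxo-2,5-dihydrofuran-2-yl]-3,7-dimethyl-1-oxoocta-2,6-dien-5-yl acetate
Product: 18 (3aS,4R,5E,8S,9E,11aS)-4-hydroxy-6,10-dimethyl-3-methylidene-2-oxo-2,3,3a,4,7,8,11,11a-octahydrocyclodeca[b]furan-8-yl acetate, via allylchromium dichloride 17 (not isolated)
Conditions: CrCl2 (8 equiv), THF, rt, 16 added by syringe pump over 10 h (final 2 mM); aqueous work-up
Reagents that add atoms: none
Why: Two equivalents of CrCl2 reduce the allylic C13–Br bond of 16 to the σ-allyl species 17 of trivalent chromium, which adds to the C6 aldehyde through its γ-carbon C7 in a closed six-membered chair transition state (Cr–O=C6···C7=C11–C13), so that the C6–C7 bond forms while the double bond moves to the exocyclic C11=C13 position. The closest known reaction type is the intramolecular Nozaki–Hiyama–Kishi allylation of ω-formyl allylic bromides of the farnesyl type, which closes ten-membered germacrane rings at this same bond, together with the chromium-mediated addition of 3-(bromomethyl)butenolides to aldehydes. Ring A, the only ring closed, forms by 10-exo-trig attack of C7 on the aldehyde carbon with allylic transposition (SE2') in the metal-bearing unit. C7 is controlled by the C8 stereocenter, because the tether leaves C8 on one face of the planar butenolide and the aldehyde is taken up on the opposite face, which gives the trans ring fusion (C6 and C9 trans on ring B); C6 is controlled by the fixed geometry of the allyl unit (C8 trans to C13 across C11=C7, an E-crotyl-type reagent) and by the equatorial position of the C5 alkenyl residue in the chair, which gives the anti relationship (6R in 18) that the target requires. The step needs γ- over α-attack (ten- instead of twelve-membered ring), secured by the cyclic allyl-transposition mechanism of allylchromium reagents; cyclisation over oligomerisation, secured by slow addition at high dilution; and chemoselectivity, secured by the inertness of the allylic acetate, the enal C=C bond and the lactone toward divalent chromium.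

Step 14
Reactants: 18 (3aS,4R,5E,8S,9E,11aS)-4-hydroxy-6,10-dimethyl-3-methylidene-2-oxo-2,3,3a,4,7,8,11,11a-octahydrocyclodeca[b]furan-8-yl acetate
Product: 19 (2S,4R,5R,6S,7S,8S)-2-acetoxy-4,5-epoxy-6-hydroxygermacra-1(10)E,11(13)-dien-12,8-olide
Conditions: VO(acac)2 (5 mol %), t-BuOOH (anhydrous, decane), CH2Cl2, 0 °C
Reagents that add atoms: tert-butyl hydroperoxide, CC(C)(C)OO
Why: Hydroxyl-directed vanadium-catalysed epoxidation, in which the C6 alkoxide-bound vanadium peroxide delivers oxygen only to the neighbouring C4=C5 alkene, from the outer face of the ring syn to the hydroxyl in the A(1,3)-minimised conformer (H6 eclipsing the C4 methyl group), which should give the 4R,5R trans-oxirane while the acrylate alkene and the acetate-flanked C1=C10 alkene are not touched.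

Step 15
Reactants: 19 (2S,4R,5R,6S,7S,8S)-2-acetoxy-4,5-epoxy-6-hydroxygermacra-1(10)E,11(13)-dien-12,8-olide
Product: 20 (2S,4R,5R,6S,7R,8S)-2,6-diacetoxy-4,5-epoxygermacra-1(10)E,11(13)-dien-12,8-olide
Conditions: Ac2O, pyridine, DMAP (cat.), CH2Cl2, 0 °C to rt
Reagents that add atoms: acetic anhydride, CC(=O)OC(C)=O
Why: Acetylation of the C6 hydroxyl under mild, acid-free conditions completes the target without opening the oxirane or the lactone.

**Compound list**

1 | ethyl 3-methylbut-2-enoate | CCOC(=O)C=C(C)C | starting material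
2 | lithium 1-ethoxy-3-methylbuta-1,3-dien-1-olate (not isolated) | C=C(C)C=C(OCC)O[Li] | intermediate
3 | tert-butyl[(1-ethoxy-3-methylbuta-1,3-dien-1-yl)oxy]dimethylsilane (ketene acetal geometry not defined) | C=C(C)C=C(OCC)O[Si](C)(C)C(C)(C)C | intermediate
4 | (E)-but-2-enal (crotonaldehyde) | C/C=C/C=O | starting material
5 | ethyl (2E,5S,6E)-5-hydroxy-3-methylocta-2,6-dienoate | C/C=C/[C@@H](O)C/C(C)=C/C(=O)OCC | intermediate
6 | ethyl (2E,5S,6E)-5-{[tert-butyl(dimethyl)silyl]oxy}-3-methylocta-2,6-dienoate | C/C=C/[C@@H](O[Si](C)(C)C(C)(C)C)C/C(C)=C/C(=O)OCC | intermediate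
7 | (2E,5S,6E)-5-{[tert-butyl(dimethyl)silyl]oxy}-3-methylocta-2,6-dien-1-ol | C/C=C/[C@@H](O[Si](C)(C)C(C)(C)C)C/C(C)=C/CO | intermediate
8 | (2E,5S,6E)-5-{[tert-butyl(dimethyl)silyl]oxy}-3-methylocta-2,6-dienal | C/C=C/[C@@H](O[Si](C)(C)C(C)(C)C)C/C(C)=C/C=O | intermediate
9 | ethyl (2E,5S,6E,9S,10E)-9-{[tert-butyl(dimethyl)silyl]oxy}-5-hydroxy-3,7-dimethyldodeca-2,6,10-trienoate | C/C=C/[C@@H](O[Si](C)(C)C(C)(C)C)C/C(C)=C/[C@@H](O)C/C(C)=C/C(=O)OCC | intermediate
10 | (2E,5S,6E,9S,10E)-9-{[tert-butyl(dimethyl)silyl]oxy}-3,7-dimethyldodeca-2,6,10-triene-1,5-diol | C/C=C/[C@@H](O[Si](C)(C)C(C)(C)C)C/C(C)=C/[C@@H](O)C/C(C)=C/CO | intermediate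
11 | (2E,5S,6E,9S,10E)-9-{[tert-butyl(dimethyl)silyl]oxy}-5-hydroxy-3,7-dimethyldodeca-2,6,10-trienal | C/C=C/[C@@H](O[Si](C)(C)C(C)(C)C)C/C(C)=C/[C@@H](O)C/C(C)=C/C=O | intermediate
12 | (2E,5S,6E,9S,10E)-9-{[tert-butyl(dimethyl)silyl]oxy}-3,7-dimethyl-1-oxododeca-2,6,10-trien-5-yl acetate | C/C=C/[C@@H](O[Si](C)(C)C(C)(C)C)C/C(C)=C/[C@@H](OC(C)=O)C/C(C)=C/C=O | intermediate
13 | (2E,5S,6E,9S,10E)-9-hydroxy-3,7-dimethyl-1-oxododeca-2,6,10-trien-5-yl acetate | C/C=C/[C@@H](O)C/C(C)=C/[C@@H](OC(C)=O)C/C(C)=C/C=O | intermediate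
14 | 2-(bromomethyl)prop-2-enoic acid | C=C(CBr)C(=O)O | starting material
15 | (2E,4S,6E,8S,10E)-8-(acetyloxy)-6,10-dimethyl-12-oxododeca-2,6,10-trien-4-yl 2-(bromomethyl)prop-2-enoate | C/C=C/[C@@H](OC(=O)C(=C)CBr)C/C(C)=C/[C@@H](OC(C)=O)C/C(C)=C/C=O | intermediate
16 | (2E,5S,6E)-8-[(2S)-4-(bromomethyl)-5-oxo-2,5-dihydrofuran-2-yl]-3,7-dimethyl-1-oxoocta-2,6-dien-5-yl acetate | BrCC1=C[C@H](C/C(C)=C/[C@@H](OC(C)=O)C/C(C)=C/C=O)OC1=O | intermediate
17 | allylchromium dichloride derived from 16 (CrCl2 on C13, trivalent chromium; not isolated) | Cl[Cr](Cl)CC1=C[C@H](C/C(C)=C/[C@@H](OC(C)=O)C/C(C)=C/C=O)OC1=O | intermediate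
18 | (3aS,4R,5E,8S,9E,11aS)-4-hydroxy-6,10-dimethyl-3-methylidene-2-oxo-2,3,3a,4,7,8,11,11a-octahydrocyclodeca[b]furan-8-yl acetate | C=C1C(=O)O[C@H]2C/C(C)=C/[C@@H](OC(C)=O)C/C(C)=C/[C@@H](O)[C@H]12 | intermediate
19 | (2S,4R,5R,6S,7S,8S)-2-acetoxy-4,5-epoxy-6-hydroxygermacra-1(10)E,11(13)-dien-12,8-olide | C=C1C(=O)O[C@H]2C/C(C)=C/[C@@H](OC(C)=O)C[C@@]3(C)O[C@@H]3[C@@H](O)[C@H]12 | intermediate
20 | (2S,4R,5R,6S,7R,8S)-2,6-diacetoxy-4,5-epoxygermacra-1(10)E,11(13)-dien-12,8-olide (CNP0270851.2) | C=C1C(=O)O[C@H]2C/C(C)=C/[C@@H](OC(C)=O)C[C@@]3(C)O[C@@H]3[C@@H](OC(C)=O)[C@H]12 | target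

**Step count and risks**

Total step count: 15. Longest linear sequence: 15 steps (1 to 20; dienolate 3 from step 1 is used in steps 2 and 6).

The three steps most likely to fail:

Step 13 (closure of ring A). What may go wrong: poor facial selectivity at the aldehyde carbon, because a ten-membered chair-like transition state need not keep the C5 residue equatorial, so that the C6 epimer forms beside or instead of 18. Fallback: C6 is set by a ketone reduction and not by the C–C bond formation. Setting out from 16, the closure is run as in step 13 and the 6-epi alcohol F1 (alone or mixed with 18) is oxidised with Dess–Martin periodinane and NaHCO3 in CH2Cl2 to the C6 ketone F2. F2 is then reduced with (R)-2-methyl-CBS-oxazaborolidine and catecholborane in toluene at −78 °C, base-free conditions that should leave the acidic C7–H alone. With the trisubstituted alkenyl flank acting as the large group, this antipode should deliver hydride to the Si face of the C6 carbonyl, and the route is rejoined at 18.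

Step 14 (epoxidation). What may go wrong: poor facial selectivity if the ring populates more than one conformer, or Lewis-acid-induced transannular attack of the C1=C10 alkene on the new oxirane. Fallback: the oxirane is installed before ring closure under reagent control. Setting out from diol 10, Sharpless asymmetric epoxidation (Ti(Oi-Pr)4, D-(−)-diethyl tartrate, t-BuOOH, 4 Å sieves, CH2Cl2, −20 °C) should give epoxy diol F3, since the primary allylic alcohol reacts and the secondary C2 carbinol with its cis methyl group is a poor substrate. TEMPO/PhI(OAc)2 then gives epoxy aldehyde F4, Ac2O/pyridine gives acetate F5, and TBAF buffered with AcOH gives alcohol F6. Acid 14 with DCC/DMAP gives ester F7, and metathesis as in step 12 gives bromomethyl butenolide F8. Closure of F8 with CrCl2 as in step 13 forms the C6–C7 bond on the epoxy aldehyde and rejoins the route at 19.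

Step 12 (metathesis). What may go wrong: slow ring closure of the electron-poor 1,1-disubstituted acrylate, with catalyst decomposition or loss of the allylic bromide. Fallback: the bromide is introduced after the butenolide is in place. Setting out from 13, esterification with 2-({[tert-butyl(dimethyl)silyl]oxy}methyl)prop-2-enoic acid (DCC, DMAP) gives ester F9. Metathesis with the same catalyst gives silyloxymethyl butenolide F10, and HF·pyridine gives hydroxymethyl butenolide F11. MsCl/Et3N at −40 °C followed by LiBr in THF converts F11 into 16, where the route is rejoined.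

**Further compounds**

F1 | step 13 | C6 epimer of 18 (6-epi alcohol) | C=C1C(=O)O[C@H]2C/C(C)=C/[C@@H](OC(C)=O)C/C(C)=C/[C@H](O)[C@H]12
F2 | step 13 | C6 ketone, 2-acetoxy-6-oxogermacra-1(10)E,4E,11(13)-trien-12,8-olide | C=C1C(=O)O[C@H]2C/C(C)=C/[C@@H](OC(C)=O)C/C(C)=C/C(=O)[C@H]12
F3 | step 14 | epoxy diol, the 2,3-epoxide of 10 with the oxirane sense of the target | C/C=C/[C@@H](O[Si](C)(C)C(C)(C)C)C/C(C)=C/[C@@H](O)C[C@@]1(C)O[C@@H]1CO
F4 | step 14 | epoxy aldehyde with free C2 hydroxyl | C/C=C/[C@@H](O[Si](C)(C)C(C)(C)C)C/C(C)=C/[C@@H](O)C[C@@]1(C)O[C@@H]1C=O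
F5 | step 14 | epoxy aldehyde C2 acetate (silyl ether) | C/C=C/[C@@H](O[Si](C)(C)C(C)(C)C)C/C(C)=C/[C@@H](OC(C)=O)C[C@@]1(C)O[C@@H]1C=O
F6 | step 14 | epoxy aldehyde C2 acetate with free C8 hydroxyl | C/C=C/[C@@H](O)C/C(C)=C/[C@@H](OC(C)=O)C[C@@]1(C)O[C@@H]1C=O
F7 | step 14 | 2-(bromomethyl)acrylate of F6 | C/C=C/[C@@H](OC(=O)C(=C)CBr)C/C(C)=C/[C@@H](OC(C)=O)C[C@@]1(C)O[C@@H]1C=O
F8 | step 14 | bromomethyl butenolide epoxy aldehyde | BrCC1=C[C@H](C/C(C)=C/[C@@H](OC(C)=O)C[C@@]2(C)O[C@@H]2C=O)OC1=O
F9 | step 12 | 2-(silyloxymethyl)acrylate of 13 | C/C=C/[C@@H](OC(=O)C(=C)CO[Si](C)(C)C(C)(C)C)C/C(C)=C/[C@@H](OC(C)=O)C/C(C)=C/C=O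
F10 | step 12 | silyloxymethyl butenolide | CC(C)(C)[Si](C)(C)OCC1=C[C@H](C/C(C)=C/[C@@H](OC(C)=O)C/C(C)=C/C=O)OC1=O
F11 | step 12 | hydroxymethyl butenolide | OCC1=C[C@H](C/C(C)=C/[C@@H](OC(C)=O)C/C(C)=C/C=O)OC1=O
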